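## Retrosynthetic overview

1. Ring C is closed last: cutting the O1–C2 bond of (2R)-kazinol I gives an open (E)-cinnamyl-resorcinol whose para-hydroxystyrene unit is cyclised enantioselectively by a chiral Brønsted acid.
2. The cinnamylphenol comes from a 2'-hydroxychalcone by reductive removal of the carbonyl oxygen (the future C4).
3. The chalcone is split by a Claisen–Schmidt disconnection into a ring A acetophenone (from 2,4-dihydroxyacetophenone) and a ring B aldehyde.
4. The ring B aldehyde comes from 5-bromovanillin by a second bromination, O-demethylation, MOM protection and two-fold prenyl cross-coupling.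
5. Ring order: rings A and B are bought as benzene building blocks; pyran ring C is the only ring made, in the final step, which also sets the single stereocentre.

Assumption: the sense of induction of the new cyclisation cannot be predicted with certainty. The acid is used as the enantiomer that delivers the (2R)-product, as judged from the first run.

Abbreviations: MOM = methoxymethyl; prenyl = 3-methylbut-2-en-1-yl.

## Route

Step 1
Reactants: 1 5-bromovanillin (3-bromo-4-hydroxy-5-methoxybenzaldehyde)
Product: 2 2,3-dibromo-4-hydroxy-5-methoxybenzaldehyde (5,6-dibromovanillin)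
Conditions: Br2 (1.1 equiv), Fe powder (cat.), NaOAc, AcOH, rt
Reagents that add atoms: bromine, BrBr
Why: Electrophilic aromatic bromination goes to the free position para to the methoxy group, giving the contiguous 2,3-dibromo-4,5-dioxygenated pattern that maps onto the two prenyl and two hydroxyl positions of ring B.

Step 2
Reactants: 2 2,3-dibromo-4-hydroxy-5-methoxybenzaldehyde
Product: 3 2,3-dibromo-4,5-dihydroxybenzaldehyde
Conditions: AlCl3 (1.2 equiv), pyridine, CH2Cl2, reflux; then aq. HCl
Reagents that add atoms: none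
Why: Lewis-acid-assisted O-demethylation: aluminium chelation by the ortho-hydroxy/methoxy pair activates the methyl ether for SN2 attack by pyridine, and the aldehyde and aryl bromides are untouched.

Step 3
Reactants: 3 2,3-dibromo-4,5-dihydroxybenzaldehyde
Product: 4 2,3-dibromo-4,5-bis(methoxymethoxy)benzaldehyde
Conditions: MOMCl (3 equiv), i-Pr2NEt, CH2Cl2, 0 °C to rt
Reagents that add atoms: chloromethyl methyl ether, COCCl
Why: O-alkylation of both phenols (Williamson-type acetal formation) gives ethers that survive palladium coupling and hydroxide and can later be removed without hydrogenolysis or strong Lewis acids.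

Step 4
Reactants: 4 2,3-dibromo-4,5-bis(methoxymethoxy)benzaldehyde
Product: 5 4,5-bis(methoxymethoxy)-2,3-bis(3-methylbut-2-en-1-yl)benzaldehyde
Conditions: tributyl(3-methylbut-2-en-1-yl)stannane (2.6 equiv), Pd(PPh3)4 (10 mol %), DMF, 100 °C
Reagents that add atoms: tributyl(3-methylbut-2-en-1-yl)stannane, CC(C)=CC[Sn](CCCC)(CCCC)CCCC
Why: Two-fold Stille cross-coupling: zerovalent palladium inserts into the aldehyde-activated aryl bromides, and neutral tin-to-palladium transfer followed by reductive elimination at the less hindered allyl terminus gives the linear prenyl groups without touching the aldehyde.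

Step 5
Reactants: 6 2,4-dihydroxyacetophenone
Product: 7 1-[2-hydroxy-4-(methoxymethoxy)phenyl]ethan-1-one
Conditions: MOMCl (1.1 equiv), i-Pr2NEt, CH2Cl2, 0 °C
Reagents that add atoms: chloromethyl methyl ether, COCCl
Why: Chemoselective O-alkylation: the 2-hydroxyl is held in a hydrogen bond to the ketone, so only the 4-hydroxyl is etherified.

Step 6
Reactants: 7 1-[2-hydroxy-4-(methoxymethoxy)phenyl]ethan-1-one; 5 4,5-bis(methoxymethoxy)-2,3-bis(3-methylbut-2-en-1-yl)benzaldehyde
Product: 9 (2E)-3-[4,5-bis(methoxymethoxy)-2,3-bis(3-methylbut-2-en-1-yl)phenyl]-1-[2-hydroxy-4-(methoxymethoxy)phenyl]prop-2-en-1-one, via aldol adduct 8 (not isolated)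
Conditions: KOH (50 % aq.), EtOH, rt, 36 h; then dil. HCl to pH 5
Reagents that add atoms: none
Why: Claisen–Schmidt condensation: aldol addition of the methyl ketone enolate to the non-enolisable aldehyde and E1cB dehydration give the conjugated (E)-enone, with MOM ethers and prenyl groups inert to hydroxide.

Step 7
Reactants: 9 tris-MOM chalcone
Product: 10 (2E)-1-(2,4-dihydroxyphenyl)-3-[4,5-dihydroxy-2,3-bis(3-methylbut-2-en-1-yl)phenyl]prop-2-en-1-one
Conditions: HCl (1.25 M in MeOH), MeOH/THF, 40 °C, short reaction time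
Reagents that add atoms: none
Why: Acid-catalysed acetal exchange with methanol removes the three MOM groups at the robust chalcone stage, before any acid-sensitive para-hydroxystyrene exists, under conditions mild enough to spare the ortho-prenyl phenol.

Step 8
Reactants: 10 (2E)-1-(2,4-dihydroxyphenyl)-3-[4,5-dihydroxy-2,3-bis(3-methylbut-2-en-1-yl)phenyl]prop-2-en-1-one
Product: 14 4-[(2E)-3-[4,5-dihydroxy-2,3-bis(3-methylbut-2-en-1-yl)phenyl]prop-2-en-1-yl]benzene-1,3-diol, via tetracarbonate 11 (not isolated), via quinone methide 12 (not isolated), via tricarbonate 13 (not isolated)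
Conditions: ClCO2Et (5 equiv), Et3N, THF, 0 °C; filter; NaBH4, THF/H2O, 0 °C to rt; then degassed 1 M NaOH, rt, argon; pH 6 phosphate buffer work-up
Reagents that add atoms: ethyl chloroformate, CCOC(=O)Cl (its atoms sit only in the non-isolated compounds 11 to 13 and are gone in 14, which itself gains hydrogen only)
Why: Carbonate-assisted reductive deoxygenation of an ortho-hydroxyaryl ketone: borohydride 1,2-reduction, carbonate transfer and elimination give the ortho-quinone methide, a second hydride adds at the benzylic carbon to re-aromatise to the (E)-cinnamylphenol, and hydroxide then cleaves the remaining aryl carbonates.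

Step 9
Reactants: 14 4-[(2E)-3-[4,5-dihydroxy-2,3-bis(3-methylbut-2-en-1-yl)phenyl]prop-2-en-1-yl]benzene-1,3-diol
Product: 16 (+)-(2R)-kazinol I, 5-[(2R)-7-hydroxy-3,4-dihydro-2H-chromen-2-yl]-3,4-bis(3-methylbut-2-en-1-yl)benzene-1,2-diol, via para-quinone methide 15 (not isolated)
Conditions: 3,3'-bis(2,4,6-triisopropylphenyl)-1,1'-binaphthyl-2,2'-diyl hydrogen phosphate [TRIP] (10 mol %, enantiomer giving (2R)-16), toluene/CH2Cl2 1:1 (0.02 M), 0 °C to rt, argon
Reagents that add atoms: none
Why: Proposed new method: enantioselective 6-endo intramolecular hydroalkoxylation of a para-hydroxystyrene through a chiral-phosphate-bound para-quinone methide; the 4'-hydroxyl makes C2 the only carbon able to carry cationic character, so the weak chiral acid (too weak to protonate the prenyl alkenes) protonates C3 to give 15 as a hydrogen-bonded ion pair, and the phosphoryl oxygen, hydrogen-bonded to the tethered ring A 2-hydroxyl, delivers that oxygen to one face of C2 inside the pocket of the triisopropylphenyl groups, closing ring C and setting the (2R) centre under kinetic control; the closest known reaction types are chiral-phosphoric-acid-catalysed 1,6-additions to para-quinone methides generated in situ, chiral Brønsted-acid-catalysed intramolecular hydroalkoxylation of alkenes, and the racemic acid-mediated cyclisation of 2-cinnamylphenols to flavans.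

## Compound list

1 | 5-bromovanillin (3-bromo-4-hydroxy-5-methoxybenzaldehyde) | O=Cc1cc(OC)c(O)c(Br)c1 | starting material
2 | 2,3-dibromo-4-hydroxy-5-methoxybenzaldehyde | O=Cc1cc(OC)c(O)c(Br)c1Br | intermediate
3 | 2,3-dibromo-4,5-dihydroxybenzaldehyde | O=Cc1cc(O)c(O)c(Br)c1Br | intermediate
4 | 2,3-dibromo-4,5-bis(methoxymethoxy)benzaldehyde | O=Cc1cc(OCOC)c(OCOC)c(Br)c1Br | intermediate
5 | 4,5-bis(methoxymethoxy)-2,3-bis(3-methylbut-2-en-1-yl)benzaldehyde | O=Cc1cc(OCOC)c(OCOC)c(CC=C(C)C)c1CC=C(C)C | intermediate
6 | 2,4-dihydroxyacetophenone | CC(=O)c1ccc(O)cc1O | starting material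
7 | 1-[2-hydroxy-4-(methoxymethoxy)phenyl]ethan-1-one | CC(=O)c1ccc(OCOC)cc1O | intermediate
8 | aldol adduct, racemic 3-hydroxy-3-aryl-propan-1-one (not isolated) | COCOc1ccc(C(=O)CC(O)c2cc(OCOC)c(OCOC)c(CC=C(C)C)c2CC=C(C)C)c(O)c1 | intermediate
9 | (2E)-3-[4,5-bis(methoxymethoxy)-2,3-bis(3-methylbut-2-en-1-yl)phenyl]-1-[2-hydroxy-4-(methoxymethoxy)phenyl]prop-2-en-1-one (tris-MOM chalcone) | COCOc1ccc(C(=O)/C=C/c2cc(OCOC)c(OCOC)c(CC=C(C)C)c2CC=C(C)C)c(O)c1 | intermediate
10 | (2E)-1-(2,4-dihydroxyphenyl)-3-[4,5-dihydroxy-2,3-bis(3-methylbut-2-en-1-yl)phenyl]prop-2-en-1-one | Oc1ccc(C(=O)/C=C/c2cc(O)c(O)c(CC=C(C)C)c2CC=C(C)C)c(O)c1 | intermediate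
11 | tetrakis(ethyl carbonate) of 10 (not isolated) | CCOC(=O)Oc1ccc(C(=O)/C=C/c2cc(OC(=O)OCC)c(OC(=O)OCC)c(CC=C(C)C)c2CC=C(C)C)c(OC(=O)OCC)c1 | intermediate
12 | ortho-quinone methide with three remaining ethyl carbonates (not isolated) | CCOC(=O)OC1=CC(=O)C(=C/C=C/c2cc(OC(=O)OCC)c(OC(=O)OCC)c(CC=C(C)C)c2CC=C(C)C)C=C1 | intermediate
13 | tris(ethyl carbonate) of 14, ring A 2-hydroxyl free (not isolated) | CCOC(=O)Oc1ccc(C/C=C/c2cc(OC(=O)OCC)c(OC(=O)OCC)c(CC=C(C)C)c2CC=C(C)C)c(O)c1 | intermediate
14 | 4-[(2E)-3-[4,5-dihydroxy-2,3-bis(3-methylbut-2-en-1-yl)phenyl]prop-2-en-1-yl]benzene-1,3-diol | Oc1ccc(C/C=C/c2cc(O)c(O)c(CC=C(C)C)c2CC=C(C)C)c(O)c1 | intermediate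
15 | para-quinone methide tautomer of 14, bound to the chiral phosphate (not isolated) | O=C1C(O)=CC(=CCCc2ccc(O)cc2O)C(CC=C(C)C)=C1CC=C(C)C | intermediate
16 | (+)-(2R)-kazinol I | CC(C)=CCc1c([C@H]2CCc3ccc(O)cc3O2)cc(O)c(O)c1CC=C(C)C | target

## Step count and risk

Total steps: 9. Longest linear sequence: 8 (steps 1 to 4 and 6 to 9, from 5-bromovanillin). Step 5 is a one-step side branch.

The three steps most likely to fail:

**Step 9 (the proposed new cyclisation).** The acid may be too weak to protonate the styrene, the ee may be low, the product may slowly racemise by reversible ring opening through the quinone methide, or ring A may be C-alkylated intermolecularly. The fallback sets out from 14 and uses known chemistry. An achiral acid, (PhO)2P(O)OH (10 mol %) in CH2Cl2 at rt, effects the established acid-mediated cyclisation of a 2-cinnamylphenol to the flavan and gives racemic kazinol I F1. The racemate is then resolved by preparative supercritical-fluid chromatography on an amylose tris(3,5-dimethylphenylcarbamate) phase. The dextrorotatory (2R)-enantiomer is 16, where the fallback rejoins the route, and (2S)-kazinol I F2 is set aside.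

**Step 4 (two-fold Stille prenylation).** The second coupling sits between a prenyl group and a MOM ether, so incomplete conversion, protodebromination or branched (1,1-dimethylallyl) isomers are possible. The fallback sets out from 4 and masks the aldehyde so that an organozinc can be used. HC(OMe)3 and catalytic pyridinium p-toluenesulfonate in MeOH at rt give 2,3-dibromo-1-(dimethoxymethyl)-4,5-bis(methoxymethoxy)benzene F3. A linear-selective Negishi coupling with (3-methylbut-2-en-1-yl)zinc bromide, Pd(OAc)2 and 2-dicyclohexylphosphino-2',6'-bis(dimethylamino)biphenyl in THF at rt then gives 1-(dimethoxymethyl)-4,5-bis(methoxymethoxy)-2,3-bis(3-methylbut-2-en-1-yl)benzene F4. Brief treatment with 1 M HCl in THF at 0 °C hydrolyses the acetal only and returns to the route at 5.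

**Step 8 (carbonate/borohydride deoxygenation on the free tetraphenol).** Four carbonates must be formed and three removed again, conjugate reduction of the enone can lead to the saturated diarylpropane, and the tetraphenol is air-sensitive in base. The fallback sets out from 9, bypasses 10, and runs the deoxygenation on the classical single-phenol substrate. ClCO2Et (1.2 equiv) and Et3N give the 2'-O-(ethoxycarbonyl) chalcone F5. NaBH4 in THF/H2O converts it through the ortho-quinone methide F6 into 2-[(2E)-3-[4,5-bis(methoxymethoxy)-2,3-bis(3-methylbut-2-en-1-yl)phenyl]prop-2-en-1-yl]-5-(methoxymethoxy)phenol F7. The MOM groups are then removed under buffered, non-protic conditions with TMSOTf and 2,2'-bipyridyl in CH2Cl2/MeCN at 0 °C, which gives the tetrakis(trimethylsilyl) ether F8. Aqueous work-up hydrolyses the silyl ethers and returns to the route at 14.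

## Further compounds

F1 | step 9 | racemic kazinol I | CC(C)=CCc1c(C2CCc3ccc(O)cc3O2)cc(O)c(O)c1CC=C(C)C
F2 | step 9 | (2S)-kazinol I | CC(C)=CCc1c([C@@H]2CCc3ccc(O)cc3O2)cc(O)c(O)c1CC=C(C)C
F3 | step 4 | 2,3-dibromo-1-(dimethoxymethyl)-4,5-bis(methoxymethoxy)benzene | COC(OC)c1cc(OCOC)c(OCOC)c(Br)c1Br
F4 | step 4 | 1-(dimethoxymethyl)-4,5-bis(methoxymethoxy)-2,3-bis(3-methylbut-2-en-1-yl)benzene | COC(OC)c1cc(OCOC)c(OCOC)c(CC=C(C)C)c1CC=C(C)C
F5 | step 8 | 2'-O-(ethoxycarbonyl) derivative of chalcone 9 | CCOC(=O)Oc1cc(OCOC)ccc1C(=O)/C=C/c1cc(OCOC)c(OCOC)c(CC=C(C)C)c1CC=C(C)C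
F6 | step 8 | tris-MOM ortho-quinone methide | COCOC1=CC(=O)C(=C/C=C/c2cc(OCOC)c(OCOC)c(CC=C(C)C)c2CC=C(C)C)C=C1
F7 | step 8 | 2-[(2E)-3-[4,5-bis(methoxymethoxy)-2,3-bis(3-methylbut-2-en-1-yl)phenyl]prop-2-en-1-yl]-5-(methoxymethoxy)phenol | COCOc1ccc(C/C=C/c2cc(OCOC)c(OCOC)c(CC=C(C)C)c2CC=C(C)C)c(O)c1
F8 | step 8 | tetrakis(trimethylsilyl) ether of 14 | C[Si](C)(C)Oc1ccc(C/C=C/c2cc(O[Si](C)(C)C)c(O[Si](C)(C)C)c(CC=C(C)C)c2CC=C(C)C)c(O[Si](C)(C)C)c1
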